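## Structural features

The target is an achiral tetramer of phloroglucinol (rings A–D) with ten free phenolic OH groups and no stereocentre; the only hindered axis, between rings C and D, is not stereogenic because ring D is symmetrically substituted. Ring A (3,5-dihydroxyphenyl) is bound through an ether oxygen to C-1 of ring B, a carbon flanked by two OH groups, and the oxygen on C-4 of ring B, para to C-1, is bound to ring C. Ring C is the hub and its carbons are lettered here in ring order: Ca carries the aryloxy group, Cb an OH, Cc the only hydrogen, Cd an OH, Ce the bond to C-1 of ring D (2,4,6-trihydroxyphenyl) and Cf an OH. The real difficulty lies in two bonds at ring C that sit one carbon apart: the O–Ca ether bond, whose carbon has two oxygenated ortho neighbours, and the Ce–C-1(D) biaryl bond, which has four ortho oxygen substituents. All four rings are very electron-rich, so their free CH positions are nucleophilic towards acylating and oxidising reagents, the free polyphenol is sensitive to air in base, and the 2,2'-dihydroxybiaryl can cyclodehydrate to a dibenzofuran in hot acid. The feature the key step exploits is that Cb, Cd and Cf all carry oxygen, so ring C is the enol form of a cyclohexane-1,3,5-trione: Cf can be a ketone whose sp3 neighbours Ca and Ce already hold the aryloxy and aryl groups, and Cb–Cc–Cd can be a malonyl unit. In one sentence, ring C is created by a [3+3] double C-acylation of the methyl enol ether of a 1-aryloxy-3-arylpropan-2-one with malonyl dichloride, so that neither hindered bond is ever made between two aromatic rings.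

## Logic of the disconnections

17 to 16: the eight O–CH3 bonds are cut. Methyl ethers are chosen because the starting materials already carry them and they survive the organometallic, oxidative and acid chloride steps. The gain is a non-polar, chromatographable precursor. The demand is exhaustive ether cleavage that leaves the diaryl ether and biaryl bonds untouched.

16 to 13 and 14 (key disconnection): the Ca–Cb and Ce–Cd bonds of ring C are cut, which removes ring C altogether. The reason is that in 13 the O–Ca bond and the Ce–aryl bond are ordinary bonds to sp3 or vinylic carbon, free of the ortho crowding they have in the arene. The gain is the step from a tetra-aryl hub to an acyclic three-carbon enol ether plus the symmetrical three-carbon diacid chloride 14. The demand is acylation at carbon on both α positions, not at oxygen and not on rings A, B or D.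

13 to 11: the enol ether C–O–CH3 unit is traced back to the ketone. The methyl group is there to block the oxygen on Cf during the key step. The demand is enol ether formation without acid-induced attack of ring B on the activated carbonyl carbon.

11 to 10: an oxidation-level change at the future Cf. It allows the carbon chain to be assembled by epoxide opening; the demand is a mild, neutral oxidant.

10 to 7 and 9 (from 8): the Ce–C-1(ring D) bond is cut as a C(sp3)–C(aryl) bond. This is the bond that ends as the tetra-ortho-substituted biaryl bond, here reduced to attack of an aryl Grignard reagent on a CH2 group. The demand is opening of the epoxide at its terminal carbon.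

7 to 5 and 6: the O–Ca bond is cut as an alkyl aryl ether. The hindered diaryl ether bond of the target is thereby reduced to an SN2 reaction of a phenoxide at a primary carbon. The demand is trivial.

5 to 3 (through 4): the C-4–O bond of ring B is traced back to a C-4–CHO bond. This lets ring B come from a building block with all its oxygens in place and differentiated. The demand is aryl (not hydride) migration in the peracid oxidation.

3 to 1 and 2: the O–C(ring A) bond is cut. This is the only aryl–oxygen bond made by coupling, and it is made at the unhindered ring A carbon with the hindered partner as the nucleophile, the favourable polarity.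

## Other disconnections considered

Alternative 1: the cuts most chemists would make first are the O–Ca bond and the Ce–C-1(ring D) bond, both as couplings between intact arenes. Forward, a Suzuki–Miyaura coupling would give the hexaoxygenated biaryl, which after bromination to A1 (3-bromo-2,2',4,4',6,6'-hexamethoxy-1,1'-biphenyl) would be joined to 5 by Ullmann etherification. The chosen plan is preferred on structural and mechanistic grounds:
- A1 carries the halogen between two methoxy groups on an electron-rich ring, the least favourable case for oxidative addition and a likely one for protodehalogenation.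
- The biaryl coupling must force four ortho oxygen substituents together.
- The two problems are solved one after the other instead of in one operation.

The reversed-polarity form of this disconnection is kept as the fallback for step 7.

Alternative 2: only the Ce–Cf bond of ring C is cut, giving the linear polyketide-type ester A2 (methyl 2-[4-(3,5-dimethoxyphenoxy)-3,5-dimethoxyphenoxy]-3,5-dioxo-6-(2,4,6-trimethoxyphenyl)hexanoate), available by γ-acylation of an aryloxyacetoacetate dianion. The forward key step would be a base-mediated Claisen cyclisation of Ce onto the ester carbon, as in the biosynthesis of phloroglucinols. The step count is similar, but the mechanism is weaker: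
- The ester lies next to the acidic Ca–H, so any base able to deprotonate Ce turns the ester into part of an enolate and deactivates it.
- The free oxygen on Cd is placed to lactonise to the 4-hydroxy-2-pyranone A3 (3-[4-(3,5-dimethoxyphenoxy)-3,5-dimethoxyphenoxy]-4-hydroxy-6-[(2,4,6-trimethoxyphenyl)methyl]-2H-pyran-2-one), the expected non-enzymatic outcome for a 3,5-dioxo ester.

The chosen [3+3] closure has no free oxygen in a 1,5 relation to the acylating carbon and uses an acid chloride that enolisation cannot switch off.

Alternative 3: ring C is kept and only the O–Ca bond is cut, but it is formed from a carbene. Forward, Rh2(OAc)4 would decompose the diazo dienone A4 (4-diazo-3,5-dimethoxy-2-(2,4,6-trimethoxyphenyl)cyclohexa-2,5-dien-1-one), and the quinoid carbene would insert into the O–H bond of 5 to give the para-hydroxy diaryl ether A5. This avoids a coupling at the hindered carbon, but it is less attractive for three reasons: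
- A4 presupposes the tetra-ortho-substituted biaryl, made by a separate coupling.
- A4 needs a para-selective diazotisation.
- The electrophilic carbene must prefer O–H insertion over attack on the very electron-rich rings A and B of 5.

It therefore settles one of the two difficult bonds, not both.

Key step: step 7

Assumption: 6, 7 and 10 are handled as racemates; their single stereocentre is erased in step 5 and the target has none.

## Route

Step 1
Reactants: 1 syringaldehyde (4-hydroxy-3,5-dimethoxybenzaldehyde); 2 (3,5-dimethoxyphenyl)boronic acid
Product: 3 4-(3,5-dimethoxyphenoxy)-3,5-dimethoxybenzaldehyde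
Conditions: Cu(OAc)2 (20 mol %), pyridine, 4 Å molecular sieves, CH2Cl2, O2 (1 atm), rt
Reagents that add atoms: none
Why: Chan–Lam oxidative O-arylation; the aryl group is transferred from boron to a copper phenoxide and C–O reductive elimination from trivalent copper forms the ether at the unhindered ring A carbon. The method accepts 2,6-disubstituted phenols and leaves the aldehyde untouched.

Step 2
Reactants: 3 4-(3,5-dimethoxyphenoxy)-3,5-dimethoxybenzaldehyde
Product: 5 4-(3,5-dimethoxyphenoxy)-3,5-dimethoxyphenol, via aryl formate 4 (not isolated)
Conditions: mCPBA, CH2Cl2, 0 °C to rt; then K2CO3 (0.2 equiv), MeOH, rt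
Reagents that add atoms: mCPBA (3-chloroperoxybenzoic acid), OOC(=O)c1cccc(Cl)c1
Why: Baeyer–Villiger (Dakin-type) oxidation; in the Criegee intermediate the electron-rich ring, carrying a para aryloxy group, migrates in preference to hydride to give the aryl formate, which is methanolysed in the same flask to the phenol.

Step 3
Reactants: 5 4-(3,5-dimethoxyphenoxy)-3,5-dimethoxyphenol; 6 epichlorohydrin (racemic)
Product: 7 racemic 2-{[4-(3,5-dimethoxyphenoxy)-3,5-dimethoxyphenoxy]methyl}oxirane
Conditions: K2CO3, MeCN, 80 °C (6 in excess)
Reagents that add atoms: none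
Why: Williamson etherification; direct SN2 at the CH2Cl carbon and epoxide opening followed by reclosure lead to the same racemic glycidyl ether. The O–Ca bond of the target is made here at a primary sp3 carbon.

Step 4
Reactants: 7 racemic 2-{[4-(3,5-dimethoxyphenoxy)-3,5-dimethoxyphenoxy]methyl}oxirane; 8 2-bromo-1,3,5-trimethoxybenzene
Product: 10 racemic 1-[4-(3,5-dimethoxyphenoxy)-3,5-dimethoxyphenoxy]-3-(2,4,6-trimethoxyphenyl)propan-2-ol, via arylmagnesium bromide 9 (not isolated)
Conditions: 8, Mg turnings, THF, reflux; then CuI (10 mol %), 7, THF, −30 °C to rt; aq NH4Cl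
Reagents that add atoms: none
Why: CuI-catalysed ring opening of a terminal epoxide by an aryl Grignard reagent at the unsubstituted carbon; this C(sp3)–C(aryl) bond becomes the biaryl bond after step 7. The new carbinol centre is formed as a racemate and is removed in step 5.

Step 5
Reactants: 10 racemic 1-[4-(3,5-dimethoxyphenoxy)-3,5-dimethoxyphenoxy]-3-(2,4,6-trimethoxyphenyl)propan-2-ol
Product: 11 1-[4-(3,5-dimethoxyphenoxy)-3,5-dimethoxyphenoxy]-3-(2,4,6-trimethoxyphenyl)propan-2-one
Conditions: Dess–Martin periodinane, CH2Cl2, rt
Reagents that add atoms: none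
Why: Dess–Martin oxidation of a secondary alcohol under near-neutral conditions; aryl ethers are inert to the periodinane and the acetic acid released is too weak to cyclise the aryloxy ketone onto ring B.

Step 6
Reactants: 11 1-[4-(3,5-dimethoxyphenoxy)-3,5-dimethoxyphenoxy]-3-(2,4,6-trimethoxyphenyl)propan-2-one
Product: 13 1-[4-(3,5-dimethoxyphenoxy)-3,5-dimethoxyphenoxy]-2-methoxy-3-(2,4,6-trimethoxyphenyl)prop-1-ene (E/Z mixture; contains the regioisomeric enol ether with the double bond towards the trimethoxyphenyl side), via dimethyl ketal 12 (not isolated)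
Conditions: HC(OMe)3, MeOH, PPTS (cat.), rt; evaporate; then TMSOTf, i-Pr2NEt, CH2Cl2, −20 °C to rt; aq NaHCO3
Reagents that add atoms: trimethyl orthoformate, COC(OC)OC; methanol, CO
Why: acid-catalysed ketalisation with the orthoformate as water scavenger, then TMSOTf/amine-mediated elimination of methanol from the ketal through the oxocarbenium ion. All double-bond isomers are usable because step 7 acylates both α carbons.

Step 7
Reactants: 13 1-[4-(3,5-dimethoxyphenoxy)-3,5-dimethoxyphenoxy]-2-methoxy-3-(2,4,6-trimethoxyphenyl)prop-1-ene (isomer mixture); 14 malonyl dichloride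
Product: 16 3-[4-(3,5-dimethoxyphenoxy)-3,5-dimethoxyphenoxy]-2,2',4',6'-tetramethoxy-[1,1'-biphenyl]-4,6-diol, via acid chloride 15 (not isolated)
Conditions: 14 (1.05 equiv), Et2O–CH2Cl2, −20 °C to rt, 24 h; then aq KOH, BnEt3NCl, 0 °C, argon; acidify to pH 3
Reagents that add atoms: none
Why: The nucleophilic enol ether carbon attacks one acyl chloride of 14 with loss of HCl to give the β-methoxy enone acid chloride 15; the HCl formed re-protonates 15 to the oxocarbenium ion, which loses a proton from the other α carbon, and this transposed enol ether is acylated intramolecularly by the remaining COCl group (or the acylketene derived from it), after which two proton losses aromatise the ring to the 5-methoxyresorcinol unit of 16. The closest known reaction type is the Effenberger cyclisation of ketone enol ethers with malonyl dichloride, the α,α'-annulation that gives cyclohexane-1,3,5-trione systems such as bicyclo[3.3.1]nonane-2,4,9-triones. Ring C is closed by a 6-(enolendo)-exo-trig C-acylation that forms Ce–Cd (15 is drawn for first reaction at Ca; the other isomer of 13 reacts in the opposite order and converges). No stereocentre is created, since the sp3 centres at Ca and Ce vanish on aromatisation. The first selectivity needed is acylation at carbon instead of oxygen: the methyl group on the Cf oxygen blocks the lactonisation to a 4-hydroxy-2-pyranone that free 1,3,5-tricarbonyl chains undergo, and the only free carbonyl oxygen of 15 is in a 1,3 relation to the acid chloride and could close only a four-membered ring. The second is reaction at the enol ether in preference to rings A, B and D: no Lewis acid is present, the temperature is low, only a slight excess of 14 is used, the enol ether is the most nucleophilic π system in 13 and the second acylation is intramolecular. Aromatisation makes the sequence irreversible, and the short basic work-up hydrolyses any O-malonylated phenol.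

Step 8
Reactants: 16 3-[4-(3,5-dimethoxyphenoxy)-3,5-dimethoxyphenoxy]-2,2',4',6'-tetramethoxy-[1,1'-biphenyl]-4,6-diol
Product: 17 3-[4-(3,5-dihydroxyphenoxy)-3,5-dihydroxyphenoxy]-[1,1'-biphenyl]-2,2',4,4',6,6'-hexol (target, CNP0248644.0)
Conditions: BBr3 (16 equiv), CH2Cl2, −78 °C to rt; MeOH, then H2O, 0 °C; reversed-phase chromatography under argon
Reagents that add atoms: none
Why: Lewis acid-mediated cleavage of aryl methyl ethers; bromide attacks the methyl carbon of each boron-complexed ether. The diaryl ether and biaryl bonds offer no sp3 carbon for attack and survive, so all eight methyl groups are removed to give the achiral target.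

## Compound list

1 | syringaldehyde (4-hydroxy-3,5-dimethoxybenzaldehyde) | COc1cc(C=O)cc(OC)c1O | starting material
2 | (3,5-dimethoxyphenyl)boronic acid | COc1cc(OC)cc(B(O)O)c1 | starting material
3 | 4-(3,5-dimethoxyphenoxy)-3,5-dimethoxybenzaldehyde | COc1cc(OC)cc(Oc2c(OC)cc(C=O)cc2OC)c1 | intermediate
4 | 4-(3,5-dimethoxyphenoxy)-3,5-dimethoxyphenyl formate | COc1cc(OC)cc(Oc2c(OC)cc(OC=O)cc2OC)c1 | intermediate
5 | 4-(3,5-dimethoxyphenoxy)-3,5-dimethoxyphenol | COc1cc(OC)cc(Oc2c(OC)cc(O)cc2OC)c1 | intermediate
6 | epichlorohydrin (racemic 2-(chloromethyl)oxirane) | ClCC1CO1 | starting material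
7 | racemic 2-{[4-(3,5-dimethoxyphenoxy)-3,5-dimethoxyphenoxy]methyl}oxirane | COc1cc(OC)cc(Oc2c(OC)cc(OCC3CO3)cc2OC)c1 | intermediate
8 | 2-bromo-1,3,5-trimethoxybenzene | COc1cc(OC)c(Br)c(OC)c1 | starting material
9 | (2,4,6-trimethoxyphenyl)magnesium bromide | COc1cc(OC)c([Mg]Br)c(OC)c1 | intermediate
10 | racemic 1-[4-(3,5-dimethoxyphenoxy)-3,5-dimethoxyphenoxy]-3-(2,4,6-trimethoxyphenyl)propan-2-ol | COc1cc(OC)cc(Oc2c(OC)cc(OCC(O)Cc3c(OC)cc(OC)cc3OC)cc2OC)c1 | intermediate
11 | 1-[4-(3,5-dimethoxyphenoxy)-3,5-dimethoxyphenoxy]-3-(2,4,6-trimethoxyphenyl)propan-2-one | COc1cc(OC)cc(Oc2c(OC)cc(OCC(=O)Cc3c(OC)cc(OC)cc3OC)cc2OC)c1 | intermediate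
12 | 5-[2,2-dimethoxy-3-(2,4,6-trimethoxyphenyl)propoxy]-2-(3,5-dimethoxyphenoxy)-1,3-dimethoxybenzene (dimethyl ketal of 11) | COc1cc(OC)cc(Oc2c(OC)cc(OCC(OC)(OC)Cc3c(OC)cc(OC)cc3OC)cc2OC)c1 | intermediate
13 | 1-[4-(3,5-dimethoxyphenoxy)-3,5-dimethoxyphenoxy]-2-methoxy-3-(2,4,6-trimethoxyphenyl)prop-1-ene (E/Z mixture with its double-bond regioisomer; double-bond geometry left undefined) | COc1cc(OC)cc(Oc2c(OC)cc(OC=C(OC)Cc3c(OC)cc(OC)cc3OC)cc2OC)c1 | intermediate
14 | malonyl dichloride (propanedioyl dichloride) | ClC(=O)CC(Cl)=O | starting material
15 | 4-[4-(3,5-dimethoxyphenoxy)-3,5-dimethoxyphenoxy]-5-methoxy-3-oxo-6-(2,4,6-trimethoxyphenyl)hex-4-enoyl chloride (geometry undefined) | COc1cc(OC)cc(Oc2c(OC)cc(OC(C(=O)CC(Cl)=O)=C(OC)Cc3c(OC)cc(OC)cc3OC)cc2OC)c1 | intermediate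
16 | 3-[4-(3,5-dimethoxyphenoxy)-3,5-dimethoxyphenoxy]-2,2',4',6'-tetramethoxy-[1,1'-biphenyl]-4,6-diol | COc1cc(OC)cc(Oc2c(OC)cc(Oc3c(O)cc(O)c(-c4c(OC)cc(OC)cc4OC)c3OC)cc2OC)c1 | intermediate
17 | 3-[4-(3,5-dihydroxyphenoxy)-3,5-dihydroxyphenoxy]-[1,1'-biphenyl]-2,2',4,4',6,6'-hexol | Oc1cc(O)cc(Oc2c(O)cc(Oc3c(O)cc(O)c(-c4c(O)cc(O)cc4O)c3O)cc2O)c1 | target

## Step count and least certain steps

Total step count: 8. Longest linear sequence: 8 steps (1 to 17; the Grignard reagent 9 is made in the flask in step 4).

Step 7 (key step). Four processes may defeat it: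
- loss of the O-methyl group from the oxocarbenium intermediate by chloride attack, which frees the Cf oxygen and opens the way to lactonisation (pyranone formation) instead of the second C-acylation;
- acid-promoted attack of the activated ortho position of ring B on the oxocarbenium carbon (cyclisation towards a benzofuran);
- Friedel–Crafts acylation of rings A, B or D by 14;
- intermolecular second acylation leading to oligomers.

Fallback, by aryl–aryl and aryl–oxygen coupling of known types, setting out from 8 and 2 and coming back to the route at 17. Copper-mediated Ullmann homocoupling of 8 (Cu powder, DMF, 150 °C) would give 2,2',4,4',6,6'-hexamethoxy-1,1'-biphenyl F1. Vilsmeier–Haack monoformylation (POCl3, DMF) would give 2,2',4,4',6,6'-hexamethoxy-[1,1'-biphenyl]-3-carbaldehyde F2, and a Dakin oxidation as in step 2 the hindered phenol 2,2',4,4',6,6'-hexamethoxy-[1,1'-biphenyl]-3-ol F3. Separately, purchased 4-bromo-2,6-dimethoxyphenol F4 would be arylated with 2 under the conditions of step 1 to give 5-bromo-2-(3,5-dimethoxyphenoxy)-1,3-dimethoxybenzene F5. Ullmann etherification of F3 with the unhindered bromide F5 (CuI, picolinic acid, K3PO4, DMSO, 110 °C) would give the nonamethyl ether F6, which BBr3 as in step 8 would convert into 17.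

Step 6. The acidic ketalisation and the silyl triflate step both pass through an α-aryloxy oxocarbenium ion, and cyclodehydration onto ring B or incomplete elimination of methanol may compete. Fallback, setting out from 11 and coming back at 13: O-methylation of the dissociated potassium enolate (KHMDS, 18-crown-6, THF, −78 °C, then dimethyl sulfate) under purely basic conditions, where a hard methylating agent and a free enolate favour reaction at oxygen. No new compound is involved.

Step 8. Incomplete cleavage of the most hindered methoxy group (on Cf, between the aryloxy and aryl substituents), HBr-promoted cyclodehydration of the 2,2'-dihydroxybiaryl, and air oxidation of the free polyphenol during isolation are the likely failures. Fallback, setting out from 16 and coming back at 17: after the BBr3 treatment the crude phenol is acetylated at once (Ac2O, pyridine, DMAP) to the deca-acetate F7, which is stable and can be purified on silica; it is then deacetylated under argon (NaOMe cat., MeOH, 0 °C, acidic resin quench) to 17.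

Step 4. Slow attack of the doubly ortho-substituted aryl nucleophile may allow opening of the epoxide by bromide or Lewis acid-induced isomerisation of the epoxide by magnesium salts. Fallback, setting out from 9 and 5 and coming back at 10: allylation of 9 with allyl bromide would give 2-allyl-1,3,5-trimethoxybenzene F8. Dihydroxylation (OsO4 cat., NMO, acetone–water) would give racemic 3-(2,4,6-trimethoxyphenyl)propane-1,2-diol F9. Mitsunobu etherification of the primary hydroxyl of F9 with phenol 5 (PPh3, DIAD, THF) would give 10, so that no hindered nucleophile has to open an epoxide.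

## Further compounds

F1 | step 7 | 2,2',4,4',6,6'-hexamethoxy-1,1'-biphenyl | COc1cc(OC)c(-c2c(OC)cc(OC)cc2OC)c(OC)c1
F2 | step 7 | 2,2',4,4',6,6'-hexamethoxy-[1,1'-biphenyl]-3-carbaldehyde | COc1cc(OC)c(-c2c(OC)cc(OC)c(C=O)c2OC)c(OC)c1
F3 | step 7 | 2,2',4,4',6,6'-hexamethoxy-[1,1'-biphenyl]-3-ol | COc1cc(OC)c(-c2c(OC)cc(OC)c(O)c2OC)c(OC)c1
F4 | step 7 | 4-bromo-2,6-dimethoxyphenol (purchased) | COc1cc(Br)cc(OC)c1O
F5 | step 7 | 5-bromo-2-(3,5-dimethoxyphenoxy)-1,3-dimethoxybenzene | COc1cc(OC)cc(Oc2c(OC)cc(Br)cc2OC)c1
F6 | step 7 | 3-[4-(3,5-dimethoxyphenoxy)-3,5-dimethoxyphenoxy]-2,2',4,4',6,6'-hexamethoxy-1,1'-biphenyl | COc1cc(OC)cc(Oc2c(OC)cc(Oc3c(OC)cc(OC)c(-c4c(OC)cc(OC)cc4OC)c3OC)cc2OC)c1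
F0 | step 6 | none | none
F7 | step 8 | deca-acetate of 17 (all ten phenolic OH groups acetylated) | CC(=O)Oc1cc(OC(C)=O)cc(Oc2c(OC(C)=O)cc(Oc3c(OC(C)=O)cc(OC(C)=O)c(-c4c(OC(C)=O)cc(OC(C)=O)cc4OC(C)=O)c3OC(C)=O)cc2OC(C)=O)c1
F8 | step 4 | 2-allyl-1,3,5-trimethoxybenzene | COc1cc(OC)c(CC=C)c(OC)c1
F9 | step 4 | racemic 3-(2,4,6-trimethoxyphenyl)propane-1,2-diol | COc1cc(OC)c(CC(O)CO)c(OC)c1
A1 | alternative 1 | 3-bromo-2,2',4,4',6,6'-hexamethoxy-1,1'-biphenyl | COc1cc(OC)c(-c2c(OC)cc(OC)c(Br)c2OC)c(OC)c1
A2 | alternative 2 | methyl 2-[4-(3,5-dimethoxyphenoxy)-3,5-dimethoxyphenoxy]-3,5-dioxo-6-(2,4,6-trimethoxyphenyl)hexanoate | COC(=O)C(Oc1cc(OC)c(Oc2cc(OC)cc(OC)c2)c(OC)c1)C(=O)CC(=O)Cc1c(OC)cc(OC)cc1OC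
A3 | alternative 2 | 3-[4-(3,5-dimethoxyphenoxy)-3,5-dimethoxyphenoxy]-4-hydroxy-6-[(2,4,6-trimethoxyphenyl)methyl]-2H-pyran-2-one | O=C1OC(Cc2c(OC)cc(OC)cc2OC)=CC(O)=C1Oc1cc(OC)c(Oc2cc(OC)cc(OC)c2)c(OC)c1
A4 | alternative 3 | 4-diazo-3,5-dimethoxy-2-(2,4,6-trimethoxyphenyl)cyclohexa-2,5-dien-1-one | [N-]=[N+]=C1C(OC)=CC(=O)C(c2c(OC)cc(OC)cc2OC)=C1OC
A5 | alternative 3 | 3-[4-(3,5-dimethoxyphenoxy)-3,5-dimethoxyphenoxy]-2,2',4,4',6'-pentamethoxy-[1,1'-biphenyl]-6-ol | COc1cc(OC)cc(Oc2c(OC)cc(Oc3c(OC)cc(O)c(-c4c(OC)cc(OC)cc4OC)c3OC)cc2OC)c1
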